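## The problem

Melanocin E (16) is a flat 1-arylnaphthalene. It is numbered here so that C1 bears the 4-methoxyphenyl ring C, C2 and C3 bear the formamido groups, C4 is CH, C4a and C8a are the fusion carbons, and C6 and C7 of ring A bear the catechol hydroxyls; ring B holds the nitrogens. There is no stereocentre, and the C1–aryl axis is not stereogenic because ring C is para-substituted, so no centre has to control another and the task is purely regiochemical. Ring B carries four different neighbours in a row (aryl, N, N, H), and the nitrogens sit on the two β-positions C2 and C3, which electrophilic substitution of a finished naphthalene avoids in favour of C4, C5 and C8; the ring therefore has to be built with its substituents in place. Three groups will not stand rough handling: the vicinal bis-formamide, which acid or heat closes to a naphtho[2,3-d]imidazole and which acid or base hydrolyses; the catechol, which oxidises easily, the more so beside an electron-rich diamine; and the single methyl ether of ring C, which must outlast the unmasking of the ring A oxygens. Formyl groups and free phenols therefore belong at the very end, under neutral conditions, and the two nitrogens need robust earlier forms that can be told apart. The feature that opens the problem is that the C2 nitrogen lies next to the aryl-bearing C1 while C3 can begin as oxygen. Written as an aryl alkyne (C1≡C2), a ketone (C3) and a benzylic methylene on ring A (C4), the skeleton is an ynone in which a nitrogen-centred radical adding at C2 leaves its spin on C1, within reach of C8a.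

## Retrosynthesis

**O–benzyl.** The last cut is made at the two O–CH2Ph bonds of bis(benzyl ether) 15. Hydrogenolysis is neutral and touches neither formamide nor the anisyl ether. A methylenedioxy acetal would instead have to be opened with BCl3 in the presence of two Lewis-basic formamides, which invites cyclodehydration to the imidazole. The price is that no hydrogenation over palladium may be used before the end.

**N–CHO.** Both N–CHO bonds of 15 are cut to give diamine 14. Formamides would survive neither the aqueous acid nor the palladium-catalysed step that come earlier, and a free 1,2-diamine lets both be installed in one operation. The forward reaction must acylate the hindered C2 amine before the mono-formamide can cyclise, which calls for a reactive formyl donor in the cold.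

**Nitro to amine.** Diamine 14 is traced to nitroamine 13 by a change of oxidation level at the C2 nitrogen alone. Holding that nitrogen as a nitro group differentiates the two nitrogens without a protecting group and keeps the air-sensitive diamine out of the route until it is needed. The reduction has to spare the benzyl ethers, so iron is asked for rather than hydrogen.

**C3–N.** The C3–N bond of 13 is cut to give triflate 11. Displacement by ammonia under activation by the neighbouring nitro group looks shorter but is weak here. Charge from attack at C3 reaches the C2 nitro group only through an ortho-quinoid form of ring A, the nitro group is twisted by the flanking anisyl ring, and a hard nucleophile tends to attack sulfur. Oxidative addition of zerovalent palladium needs no such activation, so a Buchwald–Hartwig coupling with benzophenone imine followed by hydrolysis is chosen. The precursor is simpler by one nitrogen.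

**O–S.** Triflate 11 comes from nitronaphthol 10 by cutting the O–S bond. The C3 oxygen left by the ring-forming step thus becomes the handle for the second nitrogen.

**C2–N and C1–C8a (key cut).** Nitronaphthol 10 is opened at these two bonds, which removes ring B and the first nitrogen together and leaves the acyclic ynone 7 and tert-butyl nitrite (8). Nitration of a preformed 1-aryl-3-naphthol would strike C4; this cut fixes nitrogen on C2 by the order of bond formation. An electrophile-induced closure would put a halogen on C2 and leave a hindered C2–N coupling to be done; this cut avoids it. The forward reaction must add NO2 at C2, close at C8a rather than at the ipso carbon or the hindered ortho carbon, and leave the acidic C4 methylene alone.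

**C2–C3.** Ynone 7 is cut between the carbonyl carbon C3 and the alkyne carbon C2 into Weinreb amide 3 and 1-ethynyl-4-methoxybenzene (4). An arylacetyl chloride under Sonogashira-type conditions would form a ketene, and an aldehyde would add an oxidation step; the amide stops cleanly at the ketone. The forward step asks for addition without deprotonation of the benzylic position.

**Amide N–acyl.** Amide 3 comes from the acid 1. All seventeen skeletal carbons of 16 are then present in 1 and 4, and only the two formyl carbons are added later.

## Roads not taken

**Alternative 1:** The cut removes C2–C3, C1–C8a and C4–C4a at once. In the forward sense, Pd2(dba)3 with P(o-tolyl)3 would join the two alkynes of the aminal-bridged bis-ynamide A2 with the aryne released by CsF from silyl triflate A3, giving the tosylated cyclic aminal A1 with ring B and a five-membered N–CH2–N ring closed together.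
- Merits: it is the most convergent of the four plans. Three C–C bonds form in one step, both nitrogens are placed by construction, and the symmetrical aryne raises no regiochemical question on ring A.
- Weak points: A2 is an unsymmetrical bis-ynamide with one terminal ynamide; it needs two different N-alkynylations and is labile. Zerovalent palladium also trimerises arynes and forms 2:1 adducts. After the key step, two sulfonyl groups on hindered anilide nitrogens and the aminal carbon must be removed by dissolving-metal or SmI2 chemistry before formylation, and the acetal then still has to be opened with BCl3.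
- Comparison: this road is better on convergence and on the nitrogen question, since the chosen plan needs a separate palladium-catalysed amination for the C3 nitrogen. The chosen plan sets against it a two-step precursor from catalogue compounds and nitrogens that are unveiled by a mild hydrolysis and an iron reduction instead of sulfonamide cleavage.

**Alternative 2:** The cut is at C4–C4a and C1–C8a. The aryne from A3 would add across the diene ends of the fully substituted 2-pyrone A5, and loss of CO2 from the bridged lactone would give diester A4.
- Merits: aryne/2-pyrone cycloaddition with decarboxylation is an established naphthalene synthesis, and the substituent order on ring B is fixed by the pyrone.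
- Weak points: the step delivers carbon, not nitrogen, at C2 and C3. Both esters of A4 would have to be hydrolysed (the C2 ester is flanked by the aryl ring) and degraded by a double Curtius rearrangement, in which a vicinal pair tends to close to an anhydride or a cyclic urea. A5 is an electron-poor diene, poorly matched with an electrophilic aryne, and itself needs several steps.
- Comparison: the key step of this road is more secure than a radical cascade without direct precedent on its substrate class, and that is conceded. The chosen plan sets against it that nitrogen arrives on C2 in the ring-forming event and the diamine is reached three steps later without any carbon-to-nitrogen degradation.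

**Alternative 3:** The cut is at C3–C4 and C4–C4a. Acid and trimethyl orthoformate would put a formyl-level carbon on the free ring carbon of imidazolone A7, the oxocarbenium ion would be attacked by ring A, and loss of methanol and of the C1 hydrogen would give the naphthimidazolone A6 (a Bradsher-type closure).
- Merits: both nitrogens are present from the start, the closure is an electrophilic substitution para to a ring A oxygen, and it uses the same benzyl protection as the chosen route.
- Weak points: A7 needs its own multi-step synthesis. N- and C-formylation of the imidazolone compete. Above all, the cyclic urea of an aromatic 1,2-diamine is among the most hydrolysis-resistant carbonyl derivatives, and opening A6 to diamine 14 would need hot strong base or acid.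
- Comparison: regiocontrol on ring A is probably better here than in a radical closure. The chosen plan sets against it that its nitrogens are freed under mild conditions and that its precursor takes two steps.

Key step: step 3

Assumption: the catechol is carried from the start as its bis(benzyl) ether, and 2-[3,4-bis(benzyloxy)phenyl]acetic acid (1), 1-ethynyl-4-methoxybenzene (4) and tert-butyl nitrite (8) are taken as catalogue compounds.

## Route

Step 1
Reactants: 1 2-[3,4-bis(benzyloxy)phenyl]acetic acid
Product: 3 2-[3,4-bis(benzyloxy)phenyl]-N-methoxy-N-methylacetamide, via acyl imidazolide 2 (not isolated)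
Conditions: CDI, CH2Cl2, rt, 1 h; then MeNHOMe·HCl, rt
Reagents that add atoms: N,O-dimethylhydroxylamine hydrochloride, CNOC.Cl; 1,1'-carbonyldiimidazole, O=C(n1ccnc1)n1ccnc1 (its imidazolyl group stays only in intermediate 2)
Why: Weinreb amide formation by CDI activation; the acyl imidazolide acylates the hydroxylamine, the liberated imidazole takes up the HCl, and the benzyl ethers are inert.

Step 2
Reactants: 3 2-[3,4-bis(benzyloxy)phenyl]-N-methoxy-N-methylacetamide; 4 1-ethynyl-4-methoxybenzene
Product: 7 1-[3,4-bis(benzyloxy)phenyl]-4-(4-methoxyphenyl)but-3-yn-2-one, via lithium acetylide 5 (not isolated), via tetrahedral lithium alkoxide 6 (not isolated)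
Conditions: 4 (1.5 equiv), nBuLi, THF, −78 °C; then 3, −78 → −20 °C; inverse quench into cold 1 M HCl
Reagents that add atoms: n-butyllithium, [Li]CCCC (its lithium stays only in intermediates 5 and 6)
Why: Weinreb ketone synthesis; the chelated tetrahedral adduct 6 cannot collapse before the quench, so no second addition occurs, and the acetylide is too weak a base to deprotonate the benzylic position competitively at −78 °C. The cold acidic quench protonates the liberated hydroxylamine so that it cannot add to the ynone in conjugate fashion.

Step 3
Reactants: 7 1-[3,4-bis(benzyloxy)phenyl]-4-(4-methoxyphenyl)but-3-yn-2-one; 8 tert-butyl nitrite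
Product: 10 6,7-bis(benzyloxy)-4-(4-methoxyphenyl)-3-nitronaphthalen-2-ol, via keto tautomer 9 (not isolated)
Conditions: tBuONO (2.5 equiv, two portions), O2 (1 atm), MeCN, 60 °C, no acid or base
Reagents that add atoms: dioxygen, O=O (one oxygen of the nitro group)
Why: Proposed new method: tert-butyl nitrite (8) homolyses on warming to tert-butoxyl and NO, O2 turns NO into NO2, and this electrophilic radical should add to C2 of ynone 7, the alkyne carbon alpha to the carbonyl, because only that regiochemistry leaves a linear vinyl radical at C1 stabilised by the anisyl ring. The closest known reaction types are the tert-butyl nitrite nitrative cyclisations of aryl alkynoates to 3-nitrocoumarins and of 2-alkynylbiaryls to nitrophenanthrenes, and the electrophile-induced closure of 1-aryl-3-alkyn-2-ones to 3-halo-2-naphthols; what has not been shown is the nitro radical variant on this ynone class. Ring B, the only ring formed, closes when the C1 radical attacks the ortho carbon C8a of ring A through a six-membered transition state (6-endo-trig counted on the C4a–C8a bond), forming C1–C8a. The cyclohexadienyl radical is then oxidised by NO2 or O2 and loses the C8a proton, and keto tautomer 9 enolises at C4 because this makes ring B aromatic and ties the hydroxyl to the nitro group by a hydrogen bond. No stereocentre is created. Three selectivities are needed: ortho rather than ipso attack, which the unstrained six-ring transition state favours over the spiro five-ring one (an ipso adduct can still reach the same product by 1,2-shift of the vinyl carbon); closure at C8a, para to the C6 benzyloxy group, rather than at the ring A carbon wedged between the side chain and that group, which a freely rotating benzyl ether shields better than a tied-back acetal would; and addition of NO2 to the alkyne ahead of nitrosation of the acidic C4 methylene of 7 or a second nitration of 10 at C4, which the neutral medium, the limited charge of nitrite and the deactivating, hydrogen-bonded nitro group of 10 should secure.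

Step 4
Reactants: 10 6,7-bis(benzyloxy)-4-(4-methoxyphenyl)-3-nitronaphthalen-2-ol
Product: 11 6,7-bis(benzyloxy)-4-(4-methoxyphenyl)-3-nitronaphthalen-2-yl trifluoromethanesulfonate
Conditions: Tf2O, pyridine, CH2Cl2, −20 → 0 °C
Reagents that add atoms: trifluoromethanesulfonic anhydride, O=S(=O)(OS(=O)(=O)C(F)(F)F)C(F)(F)F
Why: O-sulfonylation of an acidic ortho-nitronaphthol; the hydroxyl has only one ortho substituent and triflates under standard conditions.

Step 5
Reactants: 11 6,7-bis(benzyloxy)-4-(4-methoxyphenyl)-3-nitronaphthalen-2-yl trifluoromethanesulfonate
Product: 13 6,7-bis(benzyloxy)-4-(4-methoxyphenyl)-3-nitronaphthalen-2-amine, via N-aryl diphenylmethanimine 12 (not isolated)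
Conditions: Ph2C=NH, Pd(OAc)2 (5 mol %), rac-BINAP, Cs2CO3, toluene, 90 °C; then 2 M HCl, THF, rt
Reagents that add atoms: benzophenone imine, N=C(c1ccccc1)c1ccccc1 (its nitrogen stays in 13; the diphenylmethylidene group stays only in intermediate 12)
Why: Buchwald–Hartwig amination of an electron-poor aryl triflate with benzophenone imine as ammonia surrogate; the nitro group speeds oxidative addition, the weak insoluble base Cs2CO3 limits S–O cleavage of the triflate, and dilute acid hydrolyses the imine without touching the benzyl ethers, the methyl ether or the nitro group.

Step 6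
Reactants: 13 6,7-bis(benzyloxy)-4-(4-methoxyphenyl)-3-nitronaphthalen-2-amine
Product: 14 6,7-bis(benzyloxy)-1-(4-methoxyphenyl)naphthalene-2,3-diamine
Conditions: Fe powder, NH4Cl, EtOH/THF/H2O, 75 °C; used at once
Reagents that add atoms: none
Why: Béchamp-type iron reduction of an ortho-nitroaniline to the 1,2-diamine; unlike H2 over palladium it leaves the benzyl ethers in place, so the catechol stays masked while the diamine is handled.

Step 7
Reactants: 14 6,7-bis(benzyloxy)-1-(4-methoxyphenyl)naphthalene-2,3-diamine
Product: 15 N,N'-[6,7-bis(benzyloxy)-1-(4-methoxyphenyl)naphthalene-2,3-diyl]diformamide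
Conditions: HCO2H/Ac2O (premixed at 55 °C, cooled, excess), THF, −20 → 0 °C
Reagents that add atoms: acetic formic anhydride, CC(=O)OC=O, made beforehand from formic acid, OC=O, and acetic anhydride, CC(=O)OC(C)=O
Why: N-formylation with the mixed anhydride, which transfers its more electrophilic formyl group; the excess of a reactive donor in the cold should acylate both amines before the mono-formamide can cyclodehydrate to the naphthimidazole, and no free hydroxyl competes.

Step 8
Reactants: 15 N,N'-[6,7-bis(benzyloxy)-1-(4-methoxyphenyl)naphthalene-2,3-diyl]diformamide
Product: 16 N,N'-[6,7-dihydroxy-1-(4-methoxyphenyl)naphthalene-2,3-diyl]diformamide (melanocin E)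
Conditions: H2 (1 atm), 10% Pd/C, MeOH/THF, rt; filtration and concentration under argon
Reagents that add atoms: none
Why: Hydrogenolysis of benzyl aryl ethers under neutral conditions; formamides, the anisyl methyl ether and the naphthalene core are not reduced, and the catechol is set free without acid or base.

## Compound list

1 | 2-[3,4-bis(benzyloxy)phenyl]acetic acid | OC(=O)Cc1ccc(OCc2ccccc2)c(OCc2ccccc2)c1 | starting material
2 | 2-[3,4-bis(benzyloxy)phenyl]-1-(1H-imidazol-1-yl)ethan-1-one | O=C(Cc1ccc(OCc2ccccc2)c(OCc2ccccc2)c1)n1ccnc1 | intermediate (not isolated)
3 | 2-[3,4-bis(benzyloxy)phenyl]-N-methoxy-N-methylacetamide | CON(C)C(=O)Cc1ccc(OCc2ccccc2)c(OCc2ccccc2)c1 | intermediate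
4 | 1-ethynyl-4-methoxybenzene | COc1ccc(C#C)cc1 | starting material
5 | lithium (4-methoxyphenyl)acetylide | [Li]C#Cc1ccc(OC)cc1 | intermediate (not isolated)
6 | lithium 1-[3,4-bis(benzyloxy)phenyl]-2-[methoxy(methyl)amino]-4-(4-methoxyphenyl)but-3-yn-2-olate | [Li]OC(Cc1ccc(OCc2ccccc2)c(OCc2ccccc2)c1)(C#Cc1ccc(OC)cc1)N(C)OC | intermediate (not isolated)
7 | 1-[3,4-bis(benzyloxy)phenyl]-4-(4-methoxyphenyl)but-3-yn-2-one | COc1ccc(cc1)C#CC(=O)Cc1ccc(OCc2ccccc2)c(OCc2ccccc2)c1 | intermediate
8 | tert-butyl nitrite | CC(C)(C)ON=O | starting material
9 | 6,7-bis(benzyloxy)-4-(4-methoxyphenyl)-3-nitronaphthalen-2(1H)-one | COc1ccc(cc1)C1=C([N+](=O)[O-])C(=O)Cc2cc(OCc3ccccc3)c(OCc3ccccc3)cc12 | intermediate (not isolated)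
10 | 6,7-bis(benzyloxy)-4-(4-methoxyphenyl)-3-nitronaphthalen-2-ol | COc1ccc(cc1)-c1c([N+](=O)[O-])c(O)cc2cc(OCc3ccccc3)c(OCc3ccccc3)cc12 | intermediate
11 | 6,7-bis(benzyloxy)-4-(4-methoxyphenyl)-3-nitronaphthalen-2-yl trifluoromethanesulfonate | COc1ccc(cc1)-c1c([N+](=O)[O-])c(OS(=O)(=O)C(F)(F)F)cc2cc(OCc3ccccc3)c(OCc3ccccc3)cc12 | intermediate
12 | N-[6,7-bis(benzyloxy)-4-(4-methoxyphenyl)-3-nitronaphthalen-2-yl]-1,1-diphenylmethanimine | COc1ccc(cc1)-c1c([N+](=O)[O-])c(N=C(c3ccccc3)c3ccccc3)cc2cc(OCc3ccccc3)c(OCc3ccccc3)cc12 | intermediate (not isolated)
13 | 6,7-bis(benzyloxy)-4-(4-methoxyphenyl)-3-nitronaphthalen-2-amine | COc1ccc(cc1)-c1c([N+](=O)[O-])c(N)cc2cc(OCc3ccccc3)c(OCc3ccccc3)cc12 | intermediate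
14 | 6,7-bis(benzyloxy)-1-(4-methoxyphenyl)naphthalene-2,3-diamine | COc1ccc(cc1)-c1c(N)c(N)cc2cc(OCc3ccccc3)c(OCc3ccccc3)cc12 | intermediate
15 | N,N'-[6,7-bis(benzyloxy)-1-(4-methoxyphenyl)naphthalene-2,3-diyl]diformamide | COc1ccc(cc1)-c1c(NC=O)c(NC=O)cc2cc(OCc3ccccc3)c(OCc3ccccc3)cc12 | intermediate
16 | N,N'-[6,7-dihydroxy-1-(4-methoxyphenyl)naphthalene-2,3-diyl]diformamide (melanocin E) | COc1ccc(-c2c(NC=O)c(NC=O)cc3cc(O)c(O)cc23)cc1 | target

## Step count and least certain steps

Total: 8 steps. Longest linear sequence: 8 steps (1 → 16).

**Step 3 (key step).** The C1 vinyl radical may be intercepted by O2 or NO2 before it reaches ring A. It may close at the ipso carbon and dearomatise ring A with loss of a benzyl group. Closure may occur in part at the hindered ortho carbon. The nitrite may also nitrosate the C4 methylene of 7 or nitrate 10 a second time at C4. These follow because a radical chain under O2 has several fast exits and a 2-naphthol stays nucleophilic at its alpha carbon. The fallback uses known chemistry with a different mode of activation and sets out from 7. ICl in CH2Cl2 at room temperature effects the established 6-endo-dig carbocyclisation of this ynone class and should give 6,7-bis(benzyloxy)-3-iodo-4-(4-methoxyphenyl)naphthalen-2-ol F1 with the same C1–C8a bond and ring B. Tf2O and pyridine give 6,7-bis(benzyloxy)-3-iodo-4-(4-methoxyphenyl)naphthalen-2-yl trifluoromethanesulfonate F2. A double Buchwald–Hartwig amination with benzophenone imine (Pd2(dba)3, rac-BINAP, Cs2CO3, toluene, 100 °C) replaces iodide and triflate to give N,N'-[6,7-bis(benzyloxy)-1-(4-methoxyphenyl)naphthalene-2,3-diyl]bis(1,1-diphenylmethanimine) F3. Hydrolysis with 2 M HCl in THF brings the fallback back to the route at diamine 14. It gives up the radical C2–N bond and pays with an amination at the hindered C2.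

**Step 5.** Carbonate or adventitious water may cleave the S–O bond of the nitro-activated triflate and return the naphtholate of 10, and reductive elimination next to the nitro group may be slow. The fallback reverses the polarity at C3 and sets out from 11. Miyaura borylation (PdCl2(dppf), B2pin2, KOAc, dioxane, 80 °C) gives 2-[6,7-bis(benzyloxy)-4-(4-methoxyphenyl)-3-nitronaphthalen-2-yl]-4,4,5,5-tetramethyl-1,3,2-dioxaborolane F4. Azidation catalysed by Cu(OAc)2 with NaN3 in MeOH under air gives 3-azido-6,7-bis(benzyloxy)-1-(4-methoxyphenyl)-2-nitronaphthalene F5. SnCl2·2H2O in EtOAc/EtOH below 40 °C, a temperature at which an ortho-nitroaryl azide does not yet lose nitrogen, reduces azide and nitro group together, and the fallback comes back to the route at diamine 14.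

**Step 2.** The acetylide may deprotonate the benzylic methylene of 3 instead of adding, the liberated hydroxylamine may add to the ynone during the quench, and base may isomerise 7 to an allenyl ketone. The fallback sets out from 3. Reduction with iBu2AlH in THF at −78 °C gives 2-[3,4-bis(benzyloxy)phenyl]acetaldehyde F6, which is used at once. Addition of lithium acetylide 5 at −78 °C gives racemic 1-[3,4-bis(benzyloxy)phenyl]-4-(4-methoxyphenyl)but-3-yn-2-ol F7, whose stereocentre is removed in the next operation. Oxidation with Dess–Martin periodinane buffered with NaHCO3 in CH2Cl2 comes back to the route at ynone 7.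

**Step 7.** Formylation of the hindered C2 amine may lag behind that of C3, and the mono-formamide may then cyclodehydrate to the naphthimidazole. The fallback installs the two formyl groups at different stages and sets out from 13. Neat acetic formic anhydride at room temperature formylates the nitroamine to N-[6,7-bis(benzyloxy)-4-(4-methoxyphenyl)-3-nitronaphthalen-2-yl]formamide F8. Neutral hydrogenation over sulfided Pt/C (H2, 1 atm, EtOAc, rt), which spares benzyl ethers, gives N-[3-amino-6,7-bis(benzyloxy)-4-(4-methoxyphenyl)naphthalen-2-yl]formamide F9. After filtration this is treated directly with acetic formic anhydride at −20 °C, and the fallback comes back to the route at bis-formamide 15.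

## Further compounds

F1 | step 3 | 6,7-bis(benzyloxy)-3-iodo-4-(4-methoxyphenyl)naphthalen-2-ol | COc1ccc(cc1)-c1c(I)c(O)cc2cc(OCc3ccccc3)c(OCc3ccccc3)cc12
F2 | step 3 | 6,7-bis(benzyloxy)-3-iodo-4-(4-methoxyphenyl)naphthalen-2-yl trifluoromethanesulfonate | COc1ccc(cc1)-c1c(I)c(OS(=O)(=O)C(F)(F)F)cc2cc(OCc3ccccc3)c(OCc3ccccc3)cc12
F3 | step 3 | N,N'-[6,7-bis(benzyloxy)-1-(4-methoxyphenyl)naphthalene-2,3-diyl]bis(1,1-diphenylmethanimine) | COc1ccc(cc1)-c1c(N=C(c3ccccc3)c3ccccc3)c(N=C(c3ccccc3)c3ccccc3)cc2cc(OCc3ccccc3)c(OCc3ccccc3)cc12
F4 | step 5 | 2-[6,7-bis(benzyloxy)-4-(4-methoxyphenyl)-3-nitronaphthalen-2-yl]-4,4,5,5-tetramethyl-1,3,2-dioxaborolane | COc1ccc(cc1)-c1c([N+](=O)[O-])c(B3OC(C)(C)C(C)(C)O3)cc2cc(OCc3ccccc3)c(OCc3ccccc3)cc12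
F5 | step 5 | 3-azido-6,7-bis(benzyloxy)-1-(4-methoxyphenyl)-2-nitronaphthalene | COc1ccc(cc1)-c1c([N+](=O)[O-])c(N=[N+]=[N-])cc2cc(OCc3ccccc3)c(OCc3ccccc3)cc12
F6 | step 2 | 2-[3,4-bis(benzyloxy)phenyl]acetaldehyde | O=CCc1ccc(OCc2ccccc2)c(OCc2ccccc2)c1
F7 | step 2 | 1-[3,4-bis(benzyloxy)phenyl]-4-(4-methoxyphenyl)but-3-yn-2-ol (racemic) | COc1ccc(cc1)C#CC(O)Cc1ccc(OCc2ccccc2)c(OCc2ccccc2)c1
F8 | step 7 | N-[6,7-bis(benzyloxy)-4-(4-methoxyphenyl)-3-nitronaphthalen-2-yl]formamide | COc1ccc(cc1)-c1c([N+](=O)[O-])c(NC=O)cc2cc(OCc3ccccc3)c(OCc3ccccc3)cc12
F9 | step 7 | N-[3-amino-6,7-bis(benzyloxy)-4-(4-methoxyphenyl)naphthalen-2-yl]formamide | COc1ccc(cc1)-c1c(N)c(NC=O)cc2cc(OCc3ccccc3)c(OCc3ccccc3)cc12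
A1 | alternative 1 | N,N'-ditosyl N,N'-methylene aminal of 5-(4-methoxyphenyl)naphtho[2,3-d][1,3]dioxole-6,7-diamine | COc1ccc(cc1)-c1c2N(CN(c2cc2cc3OCOc3cc12)S(=O)(=O)c1ccc(C)cc1)S(=O)(=O)c1ccc(C)cc1
A2 | alternative 1 | N-ethynyl-N-({N-[(4-methoxyphenyl)ethynyl]-4-methylbenzenesulfonamido}methyl)-4-methylbenzenesulfonamide | COc1ccc(cc1)C#CN(CN(C#C)S(=O)(=O)c1ccc(C)cc1)S(=O)(=O)c1ccc(C)cc1
A3 | alternative 1 | 6-(trimethylsilyl)-1,3-benzodioxol-5-yl trifluoromethanesulfonate | C[Si](C)(C)c1cc2OCOc2cc1OS(=O)(=O)C(F)(F)F
A4 | alternative 2 | dimethyl 5-(4-methoxyphenyl)naphtho[2,3-d][1,3]dioxole-6,7-dicarboxylate | COC(=O)c1cc2cc3OCOc3cc2c(-c2ccc(OC)cc2)c1C(=O)OC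
A5 | alternative 2 | dimethyl 6-(4-methoxyphenyl)-2-oxo-2H-pyran-4,5-dicarboxylate | COC(=O)C1=CC(=O)OC(c2ccc(OC)cc2)=C1C(=O)OC
A6 | alternative 3 | 6,7-bis(benzyloxy)-4-(4-methoxyphenyl)-1,3-dihydro-2H-naphtho[2,3-d]imidazol-2-one | COc1ccc(cc1)-c1c2NC(=O)Nc2cc2cc(OCc3ccccc3)c(OCc3ccccc3)cc12
A7 | alternative 3 | 4-{[3,4-bis(benzyloxy)phenyl](4-methoxyphenyl)methyl}-1,3-dihydro-2H-imidazol-2-one | COc1ccc(cc1)C(c1ccc(OCc2ccccc2)c(OCc2ccccc2)c1)C1=CNC(=O)N1
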